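**Retrosynthetic overview**

1. Target 9, (R)-β-tocotrienol, is a chroman-6-ol whose only stereocentre is C2; the benzene ring is bought and the dihydropyran ring (O1–C2–C3–C4–C4a–C8a) is closed last.
2. Key disconnection O1–C2 (with H returned to C3): 9 ⇒ the open, achiral hydroquinone 8; forward, a tocopherol cyclase (EC 5.5.1.24, an intramolecular lyase) performs the enantioselective 6-endo hydroalkoxylation of one of four trisubstituted double bonds.
3. Enabling feature: O1 on C8a is ortho to C4a, and C4a–C4H2–C3H2–C2(CH3)(chain) is a hydrated prenyl unit with C2 as the Markovnikov carbon; the para hydroxyl on C6 and the all-E polyprenyl tail are the handles this enzyme class binds.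
4. 8 ⇐ quinone 7 (a storage oxidation level that cannot cyclise) ⇐ dimethyl ether 6 ⇐ aryl–C1′ coupling of aryl Grignard 5 (from bromide 2, from 1) with geranylgeranyl bromide 4 (from geranylgeraniol 3).
5. All chain double bonds, including the 2′E double bond the enzyme needs, come unchanged from 3; no acid meets a free prenylhydroquinone, so no racemic background closure can compete.

Key step: step 6

Assumption: the cyclase tolerates the ring methyl ortho to the prenyl chain of 8 (the later C5 methyl), as this enzyme class tolerates the mono- and dimethyl patterns of its natural prenylquinol substrates; commercial geranylgeraniol is taken as the all-E isomer.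

**Step 1**
Reactants: 1 1,4-dimethoxy-2,5-dimethylbenzene
Product: 2 1-bromo-2,5-dimethoxy-3,6-dimethylbenzene
Conditions: NBS (1.0 equiv), MeCN, 0 °C to rt, dark
Reagents that add atoms: N-bromosuccinimide, O=C1CCC(=O)N1Br
Why: Electrophilic aromatic bromination of the electron-rich arene, in which the two free ring positions of 1 are equivalent and the first bromine slows a second substitution, so the monobromide should dominate.

**Step 2**
Reactants: 3 (2E,6E,10E)-3,7,11,15-tetramethylhexadeca-2,6,10,14-tetraen-1-ol (geranylgeraniol)
Product: 4 (2E,6E,10E)-1-bromo-3,7,11,15-tetramethylhexadeca-2,6,10,14-tetraene (geranylgeranyl bromide)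
Conditions: PBr3 (0.4 equiv), Et2O, −10 °C, dark; used crude at once
Reagents that add atoms: phosphorus tribromide, BrP(Br)Br
Why: SN2 displacement of the intermediate bromophosphite by bromide at the primary allylic carbon at low temperature, the standard preparation of polyprenyl bromides, should give 4 without allylic transposition or loss of the 2E geometry.

**Step 3**
Reactants: 2 1-bromo-2,5-dimethoxy-3,6-dimethylbenzene; 4 geranylgeranyl bromide
Product: 6 1,4-dimethoxy-2,5-dimethyl-3-[(2E,6E,10E)-3,7,11,15-tetramethylhexadeca-2,6,10,14-tetraen-1-yl]benzene, via arylmagnesium bromide 5 (not isolated)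
Conditions: Mg turnings (I2 activation), THF, reflux; then Li2CuCl4 (3 mol %), 4, THF, −20 to 0 °C
Reagents that add atoms: none
Why: Grignard formation followed by a copper-catalysed Kochi-type aryl–allyl coupling, in which attack at the primary α-carbon is secured because γ-attack would join a di-ortho-substituted aryl group to a quaternary carbon, and the SN2 path leaves the 2E double bond untouched.

**Step 4**
Reactants: 6 1,4-dimethoxy-2,5-dimethyl-3-[(2E,6E,10E)-3,7,11,15-tetramethylhexadeca-2,6,10,14-tetraen-1-yl]benzene
Product: 7 2,5-dimethyl-3-[(2E,6E,10E)-3,7,11,15-tetramethylhexadeca-2,6,10,14-tetraen-1-yl]cyclohexa-2,5-diene-1,4-dione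
Conditions: (NH4)2Ce(NO3)6 (2.5 equiv), MeCN/CH2Cl2/H2O, 0 °C, 30 min, substrate added to the oxidant
Reagents that add atoms: water, O
Why: Oxidative demethylation of a hydroquinone dimethyl ether through the arene radical cation (water adds at the two ipso carbons and methanol leaves), a reaction in routine use on polyprenylated dimethoxyarenes because the isolated trisubstituted double bonds are oxidised far more slowly than the arene.

**Step 5**
Reactants: 7 2,5-dimethyl-3-[(2E,6E,10E)-3,7,11,15-tetramethylhexadeca-2,6,10,14-tetraen-1-yl]cyclohexa-2,5-diene-1,4-dione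
Product: 8 2,5-dimethyl-3-[(2E,6E,10E)-3,7,11,15-tetramethylhexadeca-2,6,10,14-tetraen-1-yl]benzene-1,4-diol
Conditions: Na2S2O4 (excess), degassed Et2O/H2O, rt, Ar, until colourless; dried and concentrated under Ar, used at once
Reagents that add atoms: none
Why: Two-electron reduction of the quinone to the hydroquinone by dithionite under neutral conditions, chosen so that no acid meets the free prenylhydroquinone and no racemic ring closure can start.

**Step 6**
Reactants: 8 2,5-dimethyl-3-[(2E,6E,10E)-3,7,11,15-tetramethylhexadeca-2,6,10,14-tetraen-1-yl]benzene-1,4-diol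
Product: 9 (2R)-2,5,8-trimethyl-2-[(3E,7E)-4,8,12-trimethyltrideca-3,7,11-trien-1-yl]-3,4-dihydro-2H-chromen-6-ol ((R)-β-tocotrienol)
Conditions: recombinant tocopherol cyclase (EC 5.5.1.24; plant or cyanobacterial enzyme overexpressed in Escherichia coli, cell-free extract), 8 added in EtOH with 2-hydroxypropyl-β-cyclodextrin, KH2PO4/K2HPO4 buffer pH 7.3, sodium ascorbate, dithiothreitol, Ar, dark, 30 °C
Reagents that add atoms: none
Why: The cyclase protonates C2′ of the 2′E double bond of 8 (the later C3) with an active-site acid while the phenolic oxygen on C4 of 8 (the later O1) adds to the tertiary carbon C3′ (the later C2), a Markovnikov hydroalkoxylation through a tertiary-cation-like transition state that turns the open, achiral hydroquinone into the chromanol in one isomerisation without by-product. The closest known reaction is the closure of 2-methyl-6-geranylgeranyl- and 2,3-dimethyl-6-geranylgeranylbenzene-1,4-diol to δ- and γ-tocotrienol by the same enzyme class, and its chemical counterpart is the acid-catalysed chromanol closure of racemic vitamin E synthesis. The dihydropyran ring closes in the 6-endo-trig mode, both alkene carbons (the later C3 and C2) ending in the ring. C2 is the only new stereocentre and, since 8 is achiral, it is controlled by the enzyme alone, which should fold the chain so that oxygen adds to the Re face of C3′ and gives R. The step needs chemoselectivity for the 2′ double bond over the 6′, 10′ and 14′ double bonds (no polyene cyclisation, which a Brønsted or Lewis acid would start in the chain) and enantioselectivity; both should be secured by the binding of the para hydroxyl group and the all-E tail, which places only the 2′ double bond between the catalytic acid and the ortho oxygen. Regiochemistry is not in question because only the oxygen on C4 of 8 is ortho to the chain, and a 2′Z contaminant, which this enzyme class is expected to reject, should stay behind as the hydroquinone.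

**Compound list**

1 | 1,4-dimethoxy-2,5-dimethylbenzene | COc1cc(C)c(OC)cc1C | starting material
2 | 1-bromo-2,5-dimethoxy-3,6-dimethylbenzene | COc1cc(C)c(OC)c(Br)c1C | intermediate
3 | (2E,6E,10E)-3,7,11,15-tetramethylhexadeca-2,6,10,14-tetraen-1-ol (geranylgeraniol) | CC(C)=CCC/C(C)=C/CC/C(C)=C/CC/C(C)=C/CO | starting material
4 | (2E,6E,10E)-1-bromo-3,7,11,15-tetramethylhexadeca-2,6,10,14-tetraene (geranylgeranyl bromide) | CC(C)=CCC/C(C)=C/CC/C(C)=C/CC/C(C)=C/CBr | intermediate
5 | (2,5-dimethoxy-3,6-dimethylphenyl)magnesium bromide | COc1cc(C)c(OC)c([Mg]Br)c1C | intermediate (not isolated)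
6 | 1,4-dimethoxy-2,5-dimethyl-3-[(2E,6E,10E)-3,7,11,15-tetramethylhexadeca-2,6,10,14-tetraen-1-yl]benzene | COc1cc(C)c(OC)c(C/C=C(\C)CC/C=C(\C)CC/C=C(\C)CCC=C(C)C)c1C | intermediate
7 | 2,5-dimethyl-3-[(2E,6E,10E)-3,7,11,15-tetramethylhexadeca-2,6,10,14-tetraen-1-yl]cyclohexa-2,5-diene-1,4-dione | CC1=CC(=O)C(C)=C(C/C=C(\C)CC/C=C(\C)CC/C=C(\C)CCC=C(C)C)C1=O | intermediate
8 | 2,5-dimethyl-3-[(2E,6E,10E)-3,7,11,15-tetramethylhexadeca-2,6,10,14-tetraen-1-yl]benzene-1,4-diol | Cc1cc(O)c(C)c(C/C=C(\C)CC/C=C(\C)CC/C=C(\C)CCC=C(C)C)c1O | intermediate
9 | (2R)-2,5,8-trimethyl-2-[(3E,7E)-4,8,12-trimethyltrideca-3,7,11-trien-1-yl]-3,4-dihydro-2H-chromen-6-ol ((R)-β-tocotrienol) | CC(C)=CCC/C(C)=C/CC/C(C)=C/CC[C@]1(C)CCc2c(C)c(O)cc(C)c2O1 | target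

**Step count and risks**

Total step count: 6. Longest linear sequence: 5 steps (1 → 2 → 6 → 7 → 8 → 9; steps 1, 3, 4, 5, 6).

Steps most likely to fail:

Step 6. Turnover may be slow or absent because the ring methyl ortho to the chain hinders productive binding. The lipophilic substrate may also transfer poorly into the aqueous phase, and 8 may re-oxidise to the quinone before it is converted. The fallback replaces the enzymatic hydroalkoxylation by a pericyclic ring closure and an enantiomer separation, and sets out from 7. Heating 7 in pyridine under Ar should tautomerise it to the ortho-quinone methide, which closes by oxa-6π electrocyclisation to racemic 2,5,8-trimethyl-2-[(3E,7E)-4,8,12-trimethyltrideca-3,7,11-trien-1-yl]-2H-chromen-6-ol F1. Sodium in boiling EtOH should then reduce only the conjugated 3,4-double bond and give racemic β-tocotrienol F2. Preparative HPLC on a cellulose tris(3,5-dimethylphenylcarbamate) phase should separate the enantiomers, and the route is rejoined at 9.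

Step 3. The coupling may suffer from attack at the tertiary γ-carbon (allylic transposition), from erosion of the 2E geometry through a π-allyl copper intermediate, and from homocoupling of the allylic bromide. The fallback inverts the polarity and needs no protecting groups; it sets out from 4. Bu3SnLi (from Bu3SnH and LiN(iPr)2, THF, −78 °C) should convert 4 into tributyl[(2E,6E,10E)-3,7,11,15-tetramethylhexadeca-2,6,10,14-tetraen-1-yl]stannane F3. F3 is added to commercial 2,5-dimethyl-1,4-benzoquinone (CC1=CC(=O)C(C)=CC1=O) with BF3·OEt2 in CH2Cl2 at −78 °C, a Lewis-acid-mediated allylstannane–quinone coupling that should place the chain at the free ring carbon with the 2E geometry kept. After KF work-up, Ag2O in Et2O should bring the hydroquinone/quinone mixture to the quinone, and the route is rejoined at 7, so that step 4 is bypassed as well.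

Step 4. The arene radical cation may couple oxidatively through the free ring position, and the polyene chain may be oxidised under the acidic nitrate conditions. The fallback separates oxidation from quinone release and sets out from 6. Constant-current electrolysis at a Pt anode in KOH/MeOH at 0 °C (undivided cell) should give the quinone bisketal 3,3,6,6-tetramethoxy-1,4-dimethyl-2-[(2E,6E,10E)-3,7,11,15-tetramethylhexadeca-2,6,10,14-tetraen-1-yl]cyclohexa-1,4-diene F4. Mild hydrolysis of F4 (aqueous AcOH, acetone, rt) should release the quinone without any oxidant present, and the route is rejoined at 7.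

**Further compounds**

F1 | step 6 | racemic 2,5,8-trimethyl-2-[(3E,7E)-4,8,12-trimethyltrideca-3,7,11-trien-1-yl]-2H-chromen-6-ol | CC(C)=CCC/C(C)=C/CC/C(C)=C/CCC1(C)C=Cc2c(C)c(O)cc(C)c2O1
F2 | step 6 | racemic β-tocotrienol | CC(C)=CCC/C(C)=C/CC/C(C)=C/CCC1(C)CCc2c(C)c(O)cc(C)c2O1
F3 | step 3 | tributyl[(2E,6E,10E)-3,7,11,15-tetramethylhexadeca-2,6,10,14-tetraen-1-yl]stannane | CCCC[Sn](CCCC)(CCCC)C/C=C(\C)CC/C=C(\C)CC/C=C(\C)CCC=C(C)C
F4 | step 4 | 3,3,6,6-tetramethoxy-1,4-dimethyl-2-[(2E,6E,10E)-3,7,11,15-tetramethylhexadeca-2,6,10,14-tetraen-1-yl]cyclohexa-1,4-diene | COC1(OC)C=C(C)C(OC)(OC)C(C/C=C(\C)CC/C=C(\C)CC/C=C(\C)CCC=C(C)C)=C1C
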